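**Retrosynthetic overview**
1. Target 21 ⇒ MOM removal ⇒ benzylic ester C–O bond: ring-A benzylic bromide 9 + haematommic acid 19 (carboxylate SN2, which avoids a free o-hydroxymethyl benzoate that would lactonize).
2. 9 ⇒ lateral lithiation/bromination of MOM-protected methyl β-orcinolcarboxylate 7 ⇒ phenol 6 ⇒ aromatization of cyclohexane-1,3-dione 4.
3. 19 ⇒ benzyl haematommate 18 ⇒ C3 formylation of benzyl orsellinate 16 ⇒ methyl orsellinate 14 ⇒ dione 12.
4. Key C–C bonds: intermolecular Michael addition of a β-keto ester (1 or 10) to methyl crotonate 2, each followed by Dieckmann (Claisen) ring closure.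
5. Ring order: ring A (steps 1–4), ring B (steps 5–10), union (step 11), deprotection (step 12).

Assumption: the target has no stereocentre (achiral), so no enantiocontrol is needed; group-delivering reagents (Br2, MOMCl, BnBr, Cl2CHOMe and the like) are given by name and SMILES in the steps and are not numbered.

**Route**

Step 1
Reactants: 1 methyl 3-oxopentanoate; 2 methyl (E)-but-2-enoate
Product: 4 methyl 3,6-dimethyl-2,4-dioxocyclohexane-1-carboxylate, via Michael adduct 3 (not isolated)
Conditions: NaOMe (1.1 equiv), MeOH, reflux, 6 h; then aq HCl, 0 °C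
Reagents that add atoms: none
Why: The β-keto ester enolate adds to the crotonate β-carbon in an intermolecular Michael reaction (the key fragment-joining C–C bond) and the adduct closes by Dieckmann (intramolecular Claisen) condensation of the ketone α'-carbon onto the distal ester, driven by formation of the stabilized 1,3-dione enolate, while the uncontrolled stereocentres (racemic diastereomer mixture) are all erased in step 2.

Step 2
Reactants: 4 methyl 3,6-dimethyl-2,4-dioxocyclohexane-1-carboxylate
Product: 6 methyl 2,4-dihydroxy-3,6-dimethylbenzoate, via bromo-dione 5 (not isolated)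
Conditions: Br2 (1.05 equiv), DMF, 0 °C → rt, then 80 °C, 12 h
Reagents that add atoms: none
Why: Electrophilic bromination at the doubly activated C3 of the dione followed by DMF-buffered 1,4-dehydrobromination of the bis-enol (bromination–dehydrobromination aromatization of a dihydroresorcylate) gives the resorcinol and removes all stereocentres.

Step 3
Reactants: 6 methyl 2,4-dihydroxy-3,6-dimethylbenzoate
Product: 7 methyl 2,4-bis(methoxymethoxy)-3,6-dimethylbenzoate
Conditions: NaH (2.5 equiv), MOMCl (2.6 equiv), DMF, 0 °C → rt
Reagents that add atoms: chloromethyl methyl ether, COCCl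
Why: Williamson-type O-alkylation of both sodium phenoxides (NaH is needed to break the hydrogen bond of the 2-OH to the ester) installs acetal ethers that survive LDA and are later removed by mild acid.

Step 4
Reactants: 7 methyl 2,4-bis(methoxymethoxy)-3,6-dimethylbenzoate
Product: 9 methyl 6-(bromomethyl)-2,4-bis(methoxymethoxy)-3-methylbenzoate, via benzyllithium 8 (not isolated)
Conditions: LDA (1.15 equiv), THF, −78 °C, 45 min; cannulate into BrCCl2CCl2Br (1.5 equiv), THF, −78 °C; aq NH4Cl
Reagents that add atoms: 1,2-dibromo-1,1,2,2-tetrachloroethane, BrC(Cl)(Cl)C(Cl)(Cl)Br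
Why: Lateral lithiation of the o-toluate removes a proton only from the 6-methyl group because that anion is conjugated with the ortho ester, which distinguishes it unambiguously from the 3-methyl group, and inverse addition to the Br+ donor gives the monobromide by electrophilic bromination while suppressing Wurtz coupling.

Step 5
Reactants: 10 methyl 3-oxobutanoate (methyl acetoacetate); 2 methyl (E)-but-2-enoate
Product: 12 methyl 6-methyl-2,4-dioxocyclohexane-1-carboxylate, via Michael adduct 11 (not isolated)
Conditions: NaOMe (1.1 equiv), MeOH, reflux, 4 h; then aq HCl, 0 °C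
Reagents that add atoms: none
Why: The same intermolecular Michael addition of the acetoacetate enolate to the crotonate followed by Dieckmann (Claisen) cyclization of the acetyl methyl onto the distal ester gives the dihydroorsellinate, whose racemic stereocentres disappear on aromatization.

Step 6
Reactants: 12 methyl 6-methyl-2,4-dioxocyclohexane-1-carboxylate
Product: 14 methyl 2,4-dihydroxy-6-methylbenzoate, via bromo-dione 13 (not isolated)
Conditions: Br2 (1.05 equiv), DMF, 0 °C → rt, then 80 °C, 12 h
Reagents that add atoms: none
Why: Bromination between the two carbonyls and DMF-buffered loss of HBr (bromination–dehydrobromination aromatization) converts the dione into the resorcylate without nuclear bromination because the dione enol is far more nucleophilic than the chelated ester-deactivated product.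

Step 7
Reactants: 14 methyl 2,4-dihydroxy-6-methylbenzoate
Product: 15 2,4-dihydroxy-6-methylbenzoic acid (orsellinic acid)
Conditions: 2.5 M aq NaOH (6 equiv), N2, 40 °C, 24–48 h; then 2 M HCl, 0 °C, pH 2, filter cold
Reagents that add atoms: sodium hydroxide, [Na+].[OH-]
Why: Saponification (BAc2) of the hindered salicylate ester is slow but clean in aqueous hydroxide where the carboxylate salt is stable, and cold acidification avoids decarboxylation of the β-resorcylic acid.

Step 8
Reactants: 15 2,4-dihydroxy-6-methylbenzoic acid
Product: 16 benzyl 2,4-dihydroxy-6-methylbenzoate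
Conditions: BnBr (1.05 equiv), KHCO3 (1.2 equiv), DMF, rt, 16 h
Reagents that add atoms: benzyl bromide, BrCc1ccccc1
Why: Bicarbonate ionizes only the carboxylic acid, so SN2 O-alkylation with benzyl bromide gives the benzyl ester without phenol benzylation and provides an ester that can later be removed without hydrolysis.

Step 9
Reactants: 16 benzyl 2,4-dihydroxy-6-methylbenzoate
Product: 18 benzyl 3-formyl-2,4-dihydroxy-6-methylbenzoate, via chloro-ether 17 (not isolated)
Conditions: Cl2CHOMe (1.5 equiv), TiCl4 (3 equiv), CH2Cl2, −10 °C → rt; then ice/1 M HCl; chromatography to remove the minor 5-formyl isomer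
Reagents that add atoms: dichloromethyl methyl ether, COC(Cl)Cl; water, O
Why: Rieche formylation (electrophilic aromatic substitution by TiCl4-activated dichloromethyl methyl ether) occurs mainly at C3, the position between the two hydroxyls that is activated by both and favoured by titanium chelation and bond fixation of the hydrogen-bonded salicylate, and aqueous work-up hydrolyses the α-chloro ether to the aldehyde.

Step 10
Reactants: 18 benzyl 3-formyl-2,4-dihydroxy-6-methylbenzoate
Product: 19 3-formyl-2,4-dihydroxy-6-methylbenzoic acid (haematommic acid)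
Conditions: H2 (1 atm), 10% Pd/C (5 mol%), EtOAc, rt, ca. 1 h (stop at 1 equiv uptake); use directly
Reagents that add atoms: none
Why: Catalytic hydrogenolysis of the benzyl C–O bond is much faster than reduction of the strongly chelated aryl aldehyde, so the acid is freed under neutral conditions without the hydrolysis or decarboxylation problems of saponifying a hindered formyl salicylate.

Step 11
Reactants: 9 methyl 6-(bromomethyl)-2,4-bis(methoxymethoxy)-3-methylbenzoate; 19 3-formyl-2,4-dihydroxy-6-methylbenzoic acid
Product: 20 [2-(methoxycarbonyl)-3,5-bis(methoxymethoxy)-4-methylphenyl]methyl 3-formyl-2,4-dihydroxy-6-methylbenzoate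
Conditions: KHCO3 (1.1 equiv), DMF, rt, 16 h
Reagents that add atoms: none
Why: With one equivalent of bicarbonate only the carboxylic acid of 19 is ionized (its chelated phenols stay protonated), and its carboxylate oxygen displaces the primary benzylic bromide in an SN2 esterification.

Step 12
Reactants: 20 [2-(methoxycarbonyl)-3,5-bis(methoxymethoxy)-4-methylphenyl]methyl 3-formyl-2,4-dihydroxy-6-methylbenzoate
Product: 21 methyl 6-[(3-formyl-2,4-dihydroxy-6-methylbenzoyl)oxymethyl]-2,4-dihydroxy-3-methylbenzoate (target)
Conditions: conc. HCl (5 equiv), MeOH/THF 1:1, rt → 40 °C, 4–8 h; aqueous work-up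
Reagents that add atoms: none
Why: Acid-catalysed transacetalization to methanol (MOM ether cleavage) frees both phenols under conditions that leave the hindered aryl esters, the electron-poor benzylic C–O bond and the chelated aldehyde untouched, giving the achiral target.

**Compound list**
1 | methyl 3-oxopentanoate | CCC(=O)CC(=O)OC | starting material
2 | methyl (E)-but-2-enoate (methyl crotonate) | C/C=C/C(=O)OC | starting material
3 | Michael adduct: dimethyl 3-methyl-2-propanoylpentanedioate (not isolated; racemic diastereomer mixture) | CCC(=O)C(C(=O)OC)C(C)CC(=O)OC | intermediate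
4 | methyl 3,6-dimethyl-2,4-dioxocyclohexane-1-carboxylate (racemic diastereomer/enol mixture) | COC(=O)C1C(C)CC(=O)C(C)C1=O | intermediate
5 | bromo-dione: methyl 3-bromo-3,6-dimethyl-2,4-dioxocyclohexane-1-carboxylate (not isolated; racemic mixture) | COC(=O)C1C(C)CC(=O)C(C)(Br)C1=O | intermediate
6 | methyl 2,4-dihydroxy-3,6-dimethylbenzoate (methyl β-orcinolcarboxylate) | COC(=O)c1c(C)cc(O)c(C)c1O | intermediate
7 | methyl 2,4-bis(methoxymethoxy)-3,6-dimethylbenzoate | COCOc1cc(C)c(C(=O)OC)c(OCOC)c1C | intermediate
8 | benzyllithium: methyl 6-(lithiomethyl)-2,4-bis(methoxymethoxy)-3-methylbenzoate (not isolated) | [Li]Cc1cc(OCOC)c(C)c(OCOC)c1C(=O)OC | intermediate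
9 | methyl 6-(bromomethyl)-2,4-bis(methoxymethoxy)-3-methylbenzoate | COCOc1cc(CBr)c(C(=O)OC)c(OCOC)c1C | intermediate
10 | methyl 3-oxobutanoate (methyl acetoacetate) | CC(=O)CC(=O)OC | starting material
11 | Michael adduct: dimethyl 2-acetyl-3-methylpentanedioate (not isolated; racemic diastereomer mixture) | CC(=O)C(C(=O)OC)C(C)CC(=O)OC | intermediate
12 | methyl 6-methyl-2,4-dioxocyclohexane-1-carboxylate (racemic diastereomer/enol mixture) | COC(=O)C1C(C)CC(=O)CC1=O | intermediate
13 | bromo-dione: methyl 3-bromo-6-methyl-2,4-dioxocyclohexane-1-carboxylate (not isolated; racemic mixture) | COC(=O)C1C(C)CC(=O)C(Br)C1=O | intermediate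
14 | methyl 2,4-dihydroxy-6-methylbenzoate (methyl orsellinate) | COC(=O)c1c(C)cc(O)cc1O | intermediate
15 | 2,4-dihydroxy-6-methylbenzoic acid (orsellinic acid) | Cc1cc(O)cc(O)c1C(=O)O | intermediate
16 | benzyl 2,4-dihydroxy-6-methylbenzoate | Cc1cc(O)cc(O)c1C(=O)OCc1ccccc1 | intermediate
17 | chloro-ether: benzyl 3-[chloro(methoxy)methyl]-2,4-dihydroxy-6-methylbenzoate (titanium-bound, not isolated) | COC(Cl)c1c(O)cc(C)c(C(=O)OCc2ccccc2)c1O | intermediate
18 | benzyl 3-formyl-2,4-dihydroxy-6-methylbenzoate (benzyl haematommate) | Cc1cc(O)c(C=O)c(O)c1C(=O)OCc1ccccc1 | intermediate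
19 | 3-formyl-2,4-dihydroxy-6-methylbenzoic acid (haematommic acid) | Cc1cc(O)c(C=O)c(O)c1C(=O)O | intermediate
20 | [2-(methoxycarbonyl)-3,5-bis(methoxymethoxy)-4-methylphenyl]methyl 3-formyl-2,4-dihydroxy-6-methylbenzoate | COCOc1cc(COC(=O)c2c(C)cc(O)c(C=O)c2O)c(C(=O)OC)c(OCOC)c1C | intermediate
21 | methyl 6-[(3-formyl-2,4-dihydroxy-6-methylbenzoyl)oxymethyl]-2,4-dihydroxy-3-methylbenzoate (achiral) | COC(=O)c1c(COC(=O)c2c(C)cc(O)c(C=O)c2O)cc(O)c(C)c1O | target

**Step count**
Total: 12 steps. Longest linear sequence: 8 steps (steps 5 → 6 → 7 → 8 → 9 → 10 → 11 → 12, from 10 and 2 to 21). The ring-A branch (steps 1–4) joins at step 11.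

**Three steps most likely to fail, with fallbacks**

Step 4 (lateral lithiation/bromination) is the least precedented operation: the product bromide can be alkylated or re-deprotonated by unreacted 8, giving bibenzyl or dibromide. The fallback replaces the anionic bromination by a radical one on an electron-poor arene, setting out from 6 and coming back to the route at 21. Compound 6 is acetylated (Ac2O, pyridine, cat. DMAP, rt) to methyl 2,4-diacetoxy-3,6-dimethylbenzoate F1. Wohl–Ziegler bromination (NBS 1.05 equiv, AIBN, PhCF3, 85 °C) then gives methyl 2,4-diacetoxy-6-(bromomethyl)-3-methylbenzoate F2, the acetates suppressing nuclear bromination. Selectivity between the two methyl groups is not assured here, so the 3-bromomethyl isomer is removed by chromatography and the regiochemistry is confirmed by HMBC/NOE. F2 is coupled with 19 (KHCO3, DMF, rt) to [3,5-diacetoxy-2-(methoxycarbonyl)-4-methylphenyl]methyl 3-formyl-2,4-dihydroxy-6-methylbenzoate F3. Acid methanolysis of the two aryl acetates (cat. HCl, MeOH, rt) gives 21.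

Step 9 (Rieche formylation) may give too much of the 5-formyl isomer, or partial loss of the benzyl ester under TiCl4. The fallback uses a removable blocking group, setting out from 16 and coming back at 19. Monobromination of 16 (NBS 1.0 equiv, MeCN, 0 °C) occupies the competing position and gives benzyl 5-bromo-2,4-dihydroxy-6-methylbenzoate F4. Formylation (Cl2CHOMe, TiCl4, CH2Cl2, 0 °C) can then only occur at C3, giving benzyl 5-bromo-3-formyl-2,4-dihydroxy-6-methylbenzoate F5. One hydrogenolysis (H2 1 atm, Pd/C, NaOAc, EtOAc/MeOH, rt, monitored to spare the aldehyde) removes both the benzyl ester and the aryl bromine to give 19.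

Step 2 (one-pot Br2/DMF aromatization of the 3-methyl dione) carries a quaternary bromide in intermediate 5 and may give mixtures of unreacted dione and ring-brominated phenol. The fallback aromatizes through an isolable bromoarene and then removes the halogen reductively, setting out from 4 and coming back at 6. Deliberate over-bromination (Br2 2.1 equiv, AcOH, rt) gives crystalline methyl 5-bromo-2,4-dihydroxy-3,6-dimethylbenzoate F6. Hydrogenolysis of the C–Br bond (H2 1 atm, Pd/C, NaOAc, MeOH, rt) then gives 6.

**Further compounds**
F1 | step 4 | methyl 2,4-diacetoxy-3,6-dimethylbenzoate | COC(=O)c1c(C)cc(OC(C)=O)c(C)c1OC(C)=O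
F2 | step 4 | methyl 2,4-diacetoxy-6-(bromomethyl)-3-methylbenzoate | COC(=O)c1c(CBr)cc(OC(C)=O)c(C)c1OC(C)=O
F3 | step 4 | [3,5-diacetoxy-2-(methoxycarbonyl)-4-methylphenyl]methyl 3-formyl-2,4-dihydroxy-6-methylbenzoate | COC(=O)c1c(COC(=O)c2c(C)cc(O)c(C=O)c2O)cc(OC(C)=O)c(C)c1OC(C)=O
F4 | step 9 | benzyl 5-bromo-2,4-dihydroxy-6-methylbenzoate | Cc1c(Br)c(O)cc(O)c1C(=O)OCc1ccccc1
F5 | step 9 | benzyl 5-bromo-3-formyl-2,4-dihydroxy-6-methylbenzoate | Cc1c(Br)c(O)c(C=O)c(O)c1C(=O)OCc1ccccc1
F6 | step 2 | methyl 5-bromo-2,4-dihydroxy-3,6-dimethylbenzoate | COC(=O)c1c(C)c(Br)c(O)c(C)c1O
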